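**Plan**
- Numbering: naphthalene C1 (aryl), C2 (OH), C3 (CHO), C4 (H), C7 (OH), C8 (OMe). Ring A is the C4a–C8a benzo ring, ring B is C1–C4, and ring C is C1'–C6' with OMe on C3' and C4'.
- Enabling feature: the C1–C1' bond lies between the C2 oxygen and the peri C8 methoxy group. The chain C2'–C3'(OMe)–C4'(OMe)–C5' of ring C is the carbon skeleton of twofold-symmetric 2,3-dimethoxybutadiene, and C1'–C6' is a vinyl unit on C1. Ring C can therefore be grown on C1 rather than coupled to it.
- Cuts: C1'–C2' and C5'–C6' (retro-[4+2], after HNO2 and H2 are put back on ring C), then C1'=C6' (Henry) and C1–C1' (ortho-formylation). Ring B is then opened at C8a–C1 (enolate arylation) and C3=C4 (Knoevenagel).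
- Forward: ring A is bought as O-isopropylvanillin and brominated between CHO and OMe, and ring B is closed with methyl acetoacetate. C1 is formylated and made into the nitrovinyl group, then ring C is closed by cycloaddition and aromatised. Ester-to-aldehyde adjustment and a double dealkylation finish the route.
- Stereochemistry: the target has no stereocentre. The trans C1'/C6' pair of the cycloadduct comes from the E-alkene and vanishes on aromatisation.

Key step: step 7

Assumption: 4-isopropoxy-3-methoxybenzaldehyde and 2,3-dimethoxybuta-1,3-diene are taken as catalogue compounds, and the C1–C1' axis, which has only hydrogen at both ortho positions of ring C, is treated as configurationally labile, as in the target SMILES.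

Names of naphthalenes use the target numbering given above.

**Step 1**
Reactants: 1 4-isopropoxy-3-methoxybenzaldehyde
Product: 5 2-bromo-4-isopropoxy-3-methoxybenzaldehyde, via lithium α-amino alkoxide 2 (not isolated), via C2-lithiated alkoxide 3 (not isolated), via C2-brominated alkoxide 4 (not isolated)
Conditions: Me2NCH2CH2NHMe, n-BuLi, THF, −20 °C; add 1; n-BuLi (3 equiv), −20 to 0 °C; BrCCl2CCl2Br, −78 °C to rt; H2O
Reagents that add atoms: 1,2-dibromo-1,1,2,2-tetrachloroethane, BrC(Cl)(Cl)C(Cl)(Cl)Br
Why: Directed ortho-metalation of an α-amino alkoxide formed in situ, in which the chelating diamine arm and the C3 methoxy group act together on the carbon between them, the isopropyl ether offers no benzylic C–H to the base, and a positive-bromine donor quenches the aryllithium before water releases the aldehyde.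

**Step 2**
Reactants: 5 2-bromo-4-isopropoxy-3-methoxybenzaldehyde; 6 methyl acetoacetate
Product: 7 methyl 2-[(2-bromo-4-isopropoxy-3-methoxyphenyl)methylidene]-3-oxobutanoate (E/Z mixture)
Conditions: piperidine (10 mol %), AcOH (10 mol %), PhMe, Dean–Stark, reflux
Reagents that add atoms: none
Why: Knoevenagel condensation of the active methylene of 6 with the aldehyde under azeotropic removal of water, which forms C3=C4 and leaves the acetyl CH3 as the only enolisable position.

**Step 3**
Reactants: 7 methyl 2-[(2-bromo-4-isopropoxy-3-methoxyphenyl)methylidene]-3-oxobutanoate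
Product: 9 methyl 2-hydroxy-7-isopropoxy-8-methoxy-3-naphthoate, via keto tautomer 8 (not isolated)
Conditions: Pd(OAc)2 (5 mol %), XPhos (10 mol %), K3PO4 (2.5 equiv), PhMe (0.02 M), 100 °C; aq. NH4Cl
Reagents that add atoms: none
Why: Intramolecular palladium-catalysed α-arylation of a methyl ketone enolate, in which zerovalent palladium inserts into C–Br, the enolate replaces bromide on palladium and reductive elimination closes six-membered ring B at C8a–C1, while the E/Z isomers of 7 should interconvert under the hot basic conditions so that both drain through the isomer with acetyl cis to the arene, and tautomerisation of 8 to the naphthol makes the closure irreversible.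

**Step 4**
Reactants: 9 methyl 2-hydroxy-7-isopropoxy-8-methoxy-3-naphthoate
Product: 11 methyl 1-formyl-2-hydroxy-7-isopropoxy-8-methoxy-3-naphthoate, via 1-hydroxymethyl naphthol 10 (not isolated)
Conditions: MgCl2 (3 equiv), Et3N (5 equiv), (CH2O)n (8 equiv), MeCN, reflux; 1 M HCl
Reagents that add atoms: paraformaldehyde (reacts as formaldehyde), C=O
Why: Casnati–Skattebøl ortho-formylation, in which the magnesium naphthoxide delivers formaldehyde only to the free ortho carbon, which is C1 because C3 is blocked (so the electron-rich C5 and C6 of ring A are left alone), and hydride transfer from the magnesium alkoxide of 10 to a second formaldehyde gives the aldehyde.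

**Step 5**
Reactants: 11 methyl 1-formyl-2-hydroxy-7-isopropoxy-8-methoxy-3-naphthoate
Product: 12 methyl 2-(benzyloxy)-1-formyl-7-isopropoxy-8-methoxy-3-naphthoate
Conditions: BnBr, K2CO3, DMF, 50 °C
Reagents that add atoms: benzyl bromide, BrCc1ccccc1
Why: Williamson etherification of the acidic, doubly flanked naphthol with a reactive primary benzylic bromide, giving a group that is slim next to C1 and falls to the same Lewis acid as the isopropyl ether at the end.

**Step 6**
Reactants: 12 methyl 2-(benzyloxy)-1-formyl-7-isopropoxy-8-methoxy-3-naphthoate; 13 nitromethane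
Product: 14 methyl 2-(benzyloxy)-7-isopropoxy-8-methoxy-1-[(E)-2-nitrovinyl]-3-naphthoate
Conditions: NH4OAc, 13 as solvent, 100 °C
Reagents that add atoms: none
Why: Henry (nitroaldol) condensation with dehydration in the same flask, which should give the thermodynamically preferred E-nitroalkene as is usual for 2-alkoxy-1-naphthaldehydes.

**Step 7**
Reactants: 14 methyl 2-(benzyloxy)-7-isopropoxy-8-methoxy-1-[(E)-2-nitrovinyl]-3-naphthoate; 15 2,3-dimethoxybuta-1,3-diene
Product: 16 methyl 2-(benzyloxy)-1-[trans-3,4-dimethoxy-6-nitrocyclohex-3-en-1-yl]-7-isopropoxy-8-methoxy-3-naphthoate (racemic, aryl and nitro on opposite faces)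
Conditions: 15 (6 equiv), BHT (5 mol %), K2CO3 (10 mol %), PhMe, sealed tube, 120 °C
Reagents that add atoms: none
Why: The nitro group lowers the LUMO of the C1'=C6' alkene and the two methoxy groups raise the HOMO of the s-cis diene, so a concerted, asynchronous, normal-electron-demand [4+2] cycloaddition should form C1'–C2' and C6'–C5' in one suprafacial event, the closest known reaction type being the thermal Diels–Alder reaction of β-nitrostyrenes with 2-alkoxy- and 2-silyloxybutadienes. Ring C closes as a six-membered carbocycle by intermolecular [4+2] cycloaddition, with four carbons from the diene and two from the nitrovinyl group. The stereocentres C1' and C6' are fixed relative to each other by the E geometry of 14, which is carried stereospecifically into the trans aryl/nitro arrangement; no endo/exo question arises because both diene termini are CH2 groups, the adduct is racemic, and both centres are erased in step 8. No regiochemical question arises because the diene is twofold symmetric. The selectivity that is needed is periselectivity, all-carbon [4+2] rather than hetero-[4+2] through the C=C–N=O unit onto one enol ether, and it is favoured by leaving out Lewis acids and by working thermally, where the carbocycle is the thermodynamic sink. Both bonds form at alkene carbons that project away from the C2 benzyloxy and C8 methoxy groups because the vinyl group is twisted out of the naphthalene plane, and BHT with a trace of K2CO3 protects the acid-labile diene and the bis(enol ether) product.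

**Step 8**
Reactants: 16 methyl 2-(benzyloxy)-1-[trans-3,4-dimethoxy-6-nitrocyclohex-3-en-1-yl]-7-isopropoxy-8-methoxy-3-naphthoate
Product: 18 methyl 2-(benzyloxy)-1-(3,4-dimethoxyphenyl)-7-isopropoxy-8-methoxy-3-naphthoate, via nitrocyclohexadiene 17 (not isolated)
Conditions: DDQ (1.05 equiv), 4 Å MS, dry PhMe, 0 °C to rt; then DBU (3 equiv), rt to 50 °C
Reagents that add atoms: none
Why: DDQ dehydrogenation of an enol ether (allylic hydride abstraction at C2', proton loss at C5') should raise ring C to the cyclohexadiene level, where the nitro group is allylic and pushed by the C4' methoxy group, so that base-induced loss of HNO2, the aromatising event known from nitroalkene benzannulations, is driven by arene formation, while one equivalent of oxidant and dry, finally basic conditions guard against retention of the nitro group and enol ether hydrolysis.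

**Step 9**
Reactants: 18 methyl 2-(benzyloxy)-1-(3,4-dimethoxyphenyl)-7-isopropoxy-8-methoxy-3-naphthoate
Product: 19 [2-(benzyloxy)-1-(3,4-dimethoxyphenyl)-7-isopropoxy-8-methoxynaphthalen-3-yl]methanol
Conditions: LiAlH4, THF, 0 °C; H2O
Reagents that add atoms: none
Why: Hydride reduction of an aryl ester to the primary benzylic alcohol, with all ethers and arenes inert to LiAlH4.

**Step 10**
Reactants: 19 [2-(benzyloxy)-1-(3,4-dimethoxyphenyl)-7-isopropoxy-8-methoxynaphthalen-3-yl]methanol
Product: 20 2-(benzyloxy)-1-(3,4-dimethoxyphenyl)-7-isopropoxy-8-methoxynaphthalene-3-carbaldehyde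
Conditions: activated MnO2 (excess), CH2Cl2, rt
Reagents that add atoms: none
Why: Heterogeneous MnO2 oxidation of a benzylic alcohol, which stops at the aldehyde.

**Step 11**
Reactants: 20 2-(benzyloxy)-1-(3,4-dimethoxyphenyl)-7-isopropoxy-8-methoxynaphthalene-3-carbaldehyde
Product: 21 vitrofolal B, 1-(3,4-dimethoxyphenyl)-2,7-dihydroxy-8-methoxynaphthalene-3-carbaldehyde
Conditions: BCl3 (6 equiv), C6HMe5 (3 equiv), CH2Cl2, −78 °C to rt; H2O
Reagents that add atoms: none
Why: Lewis-acid dealkylation of aryl ethers, in which BCl3 cleaves the benzyl ether (helped by chelation to the C3 aldehyde, with the cation trapped by pentamethylbenzene) and the secondary isopropyl ether, while aryl methyl ethers that are not ortho to a carbonyl group should withstand BCl3 under these conditions.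

**Compound list**
1 | 4-isopropoxy-3-methoxybenzaldehyde | O=Cc1ccc(OC(C)C)c(OC)c1 | starting material
2 | lithium α-amino alkoxide from 1 and lithium [2-(dimethylamino)ethyl](methyl)amide (racemic) | [Li]OC(N(C)CCN(C)C)c1ccc(OC(C)C)c(OC)c1 | intermediate (not isolated)
3 | C2-lithiated derivative of 2 | [Li]OC(N(C)CCN(C)C)c1ccc(OC(C)C)c(OC)c1[Li] | intermediate (not isolated)
4 | C2-brominated α-amino alkoxide | [Li]OC(N(C)CCN(C)C)c1ccc(OC(C)C)c(OC)c1Br | intermediate (not isolated)
5 | 2-bromo-4-isopropoxy-3-methoxybenzaldehyde | O=Cc1ccc(OC(C)C)c(OC)c1Br | intermediate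
6 | methyl acetoacetate | CC(=O)CC(=O)OC | starting material
7 | methyl 2-[(2-bromo-4-isopropoxy-3-methoxyphenyl)methylidene]-3-oxobutanoate (E/Z mixture) | COC(=O)C(=Cc1ccc(OC(C)C)c(OC)c1Br)C(C)=O | intermediate
8 | methyl 7-isopropoxy-8-methoxy-2-oxo-1,2-dihydronaphthalene-3-carboxylate | COC(=O)C1=Cc2ccc(OC(C)C)c(OC)c2CC1=O | intermediate (not isolated)
9 | methyl 2-hydroxy-7-isopropoxy-8-methoxy-3-naphthoate | COC(=O)c1cc2ccc(OC(C)C)c(OC)c2cc1O | intermediate
10 | methyl 2-hydroxy-1-(hydroxymethyl)-7-isopropoxy-8-methoxy-3-naphthoate (present as its magnesium salt) | COC(=O)c1cc2ccc(OC(C)C)c(OC)c2c(CO)c1O | intermediate (not isolated)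
11 | methyl 1-formyl-2-hydroxy-7-isopropoxy-8-methoxy-3-naphthoate | COC(=O)c1cc2ccc(OC(C)C)c(OC)c2c(C=O)c1O | intermediate
12 | methyl 2-(benzyloxy)-1-formyl-7-isopropoxy-8-methoxy-3-naphthoate | COC(=O)c1cc2ccc(OC(C)C)c(OC)c2c(C=O)c1OCc1ccccc1 | intermediate
13 | nitromethane | C[N+](=O)[O-] | starting material
14 | methyl 2-(benzyloxy)-7-isopropoxy-8-methoxy-1-[(E)-2-nitrovinyl]-3-naphthoate | COC(=O)c1cc2ccc(OC(C)C)c(OC)c2c(/C=C/[N+](=O)[O-])c1OCc1ccccc1 | intermediate
15 | 2,3-dimethoxybuta-1,3-diene | C=C(OC)C(OC)=C | starting material
16 | methyl 2-(benzyloxy)-1-[trans-3,4-dimethoxy-6-nitrocyclohex-3-en-1-yl]-7-isopropoxy-8-methoxy-3-naphthoate (racemic, one enantiomer drawn) | COC(=O)c1cc2ccc(OC(C)C)c(OC)c2c([C@@H]2CC(OC)=C(OC)C[C@H]2[N+](=O)[O-])c1OCc1ccccc1 | intermediate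
17 | methyl 2-(benzyloxy)-1-[trans-3,4-dimethoxy-6-nitrocyclohexa-2,4-dien-1-yl]-7-isopropoxy-8-methoxy-3-naphthoate (racemic, one enantiomer drawn) | COC(=O)c1cc2ccc(OC(C)C)c(OC)c2c([C@@H]2C=C(OC)C(OC)=C[C@H]2[N+](=O)[O-])c1OCc1ccccc1 | intermediate (not isolated)
18 | methyl 2-(benzyloxy)-1-(3,4-dimethoxyphenyl)-7-isopropoxy-8-methoxy-3-naphthoate | COC(=O)c1cc2ccc(OC(C)C)c(OC)c2c(-c2ccc(OC)c(OC)c2)c1OCc1ccccc1 | intermediate
19 | [2-(benzyloxy)-1-(3,4-dimethoxyphenyl)-7-isopropoxy-8-methoxynaphthalen-3-yl]methanol | OCc1cc2ccc(OC(C)C)c(OC)c2c(-c2ccc(OC)c(OC)c2)c1OCc1ccccc1 | intermediate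
20 | 2-(benzyloxy)-1-(3,4-dimethoxyphenyl)-7-isopropoxy-8-methoxynaphthalene-3-carbaldehyde | O=Cc1cc2ccc(OC(C)C)c(OC)c2c(-c2ccc(OC)c(OC)c2)c1OCc1ccccc1 | intermediate
21 | vitrofolal B | COc1ccc(-c2c(O)c(C=O)cc3ccc(O)c(OC)c23)cc1OC | target

Total step count: 11. Longest linear sequence: 11 steps (1 to 21); compounds 6, 13 and 15 are bought.

**Steps most likely to fail**

Step 7. The twisted nitrovinyl group, flanked on both sides, may react too slowly. Diene polymerisation or hetero-cycloaddition through the nitro group would then take over.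
- The fallback gives up building ring C and makes the C1–C1' bond by cross-coupling. It sets out from 9 and rejoins the route at 18.
- Bromination of 9 with NBS in MeCN at 0 °C should go ortho to the free naphthol and give methyl 1-bromo-2-hydroxy-7-isopropoxy-8-methoxy-3-naphthoate F1.
- BnBr and K2CO3 in DMF should convert F1 into methyl 2-(benzyloxy)-1-bromo-7-isopropoxy-8-methoxy-3-naphthoate F2.
- Suzuki–Miyaura coupling of F2 with 3,4-dimethoxyphenylboronic acid (Pd(OAc)2, SPhos, K3PO4, PhMe/H2O, 100 °C) should give 18. The boronic acid has no ortho substituent.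

Step 3. Several processes could erode the ring closure:
- slow oxidative addition at the doubly ortho-flanked C–Br bond;
- slow E/Z interconversion;
- arylation at the enolate oxygen instead of carbon;
- Michael oligomerisation of the enolate.

The fallback uses a symmetric bis(β-keto ester), so that both ring-B bonds come from stabilised carbanions and alkene geometry does not matter. It sets out from 5 and rejoins the route at 9.
- A domino Knoevenagel/Hurtley-type C-arylation of 5 with dimethyl 3-oxopentanedioate (CuI, 2-picolinic acid, Cs2CO3, dioxane, 100 °C) should give dimethyl 2-hydroxy-7-isopropoxy-8-methoxynaphthalene-1,3-dicarboxylate F3.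
- Exhaustive saponification (KOH, aq. DMSO, heat, then HCl) should give 2-hydroxy-7-isopropoxy-8-methoxynaphthalene-1,3-dicarboxylic acid F4.
- Warming F4 in aqueous acid should remove only the C1 carboxyl group, because ipso-protonation of a 2-naphthol at C1 is easy. The product is 2-hydroxy-7-isopropoxy-8-methoxy-3-naphthoic acid F5.
- MeI and KHCO3 in DMF should esterify the carboxylate of F5 and give 9.

Step 8. A second dehydrogenation could outrun the loss of HNO2, so that the nitro group stays on ring C. Acid set free in the oxidation could also hydrolyse the enol ethers.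
- The fallback removes the nitro group reductively before any oxidation. It sets out from 16 and rejoins the route at 18.
- Radical denitration of 16 (Bu3SnH, AIBN, PhMe, reflux) should give methyl 2-(benzyloxy)-1-(3,4-dimethoxycyclohex-3-en-1-yl)-7-isopropoxy-8-methoxy-3-naphthoate F6.
- Double dehydrogenation of F6 with DDQ (2.2 equiv, dry dioxane, rt to 60 °C) should give 18.

**Further compounds**
F1 | step 7 | methyl 1-bromo-2-hydroxy-7-isopropoxy-8-methoxy-3-naphthoate | COC(=O)c1cc2ccc(OC(C)C)c(OC)c2c(Br)c1O
F2 | step 7 | methyl 2-(benzyloxy)-1-bromo-7-isopropoxy-8-methoxy-3-naphthoate | COC(=O)c1cc2ccc(OC(C)C)c(OC)c2c(Br)c1OCc1ccccc1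
F3 | step 3 | dimethyl 2-hydroxy-7-isopropoxy-8-methoxynaphthalene-1,3-dicarboxylate | COC(=O)c1cc2ccc(OC(C)C)c(OC)c2c(C(=O)OC)c1O
F4 | step 3 | 2-hydroxy-7-isopropoxy-8-methoxynaphthalene-1,3-dicarboxylic acid | OC(=O)c1cc2ccc(OC(C)C)c(OC)c2c(C(O)=O)c1O
F5 | step 3 | 2-hydroxy-7-isopropoxy-8-methoxy-3-naphthoic acid | OC(=O)c1cc2ccc(OC(C)C)c(OC)c2cc1O
F6 | step 8 | methyl 2-(benzyloxy)-1-(3,4-dimethoxycyclohex-3-en-1-yl)-7-isopropoxy-8-methoxy-3-naphthoate (racemic, one enantiomer drawn) | COC(=O)c1cc2ccc(OC(C)C)c(OC)c2c([C@@H]2CC(OC)=C(OC)CC2)c1OCc1ccccc1
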